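**One-step habit.** In a one-step world the rate follows the concentrations of free catalyst and reagent, so at fixed mol% and equivalents the percent made per hour follows the charge.

the same everywhere: free catalyst 0.48 mol%

| flask | substrate | reagent | remark | time |
|---|---|---|---|---|
| beta | 0.56 M | 0.95 equiv | run made earlier |  |
| gamma | 0.28 M | 0.95 equiv | run made earlier |  |
| delta | 1.1 M | 0.95 equiv | run made earlier |  |
| Thursday's | 0.56 M (fed, over 7.50 h) | 0.950 equiv | all but substrate at the start; substrate goes in evenly over 7.50 h, the run ends at 15 h | 15 h |
| Saturday's | 0.56 M | 0.950 equiv | everything together in a closed stirred flask, run for 15 h | 15 h |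
| Sunday's | 0.56 M | 0.950 equiv | a single well-mixed tank run continuously and read at steady state, 15 h in it on average |  |
| Monday's | 0.56 M | 0.950 equiv (fed, over 7.50 h) | a stirred flask in which reagent is dosed at a steady rate over 7.50 h without added volume, worked up at 15 h | 15 h |

| beta: time / h | beta: product / % | gamma: time / h | gamma: product / % | delta: time / h | delta: product / % |
|---|---|---|---|---|---|
| 1.33 | 11.7 | 1.33 | 7.3 | 1.33 | 14.2 |
| 4.00 | 30.6 | 4.00 | 20.6 | 4.00 | 40.8 |
| 8.00 | 54.9 | 8.00 | 38.6 | 8.00 | 69.1 |
| 10.0 | 64.8 | 10.0 | 45.9 | 10.0 | 80.0 |
| 15.0 | 81.4 | 15.0 | 61.7 | 15.0 | 92.0 |

(standard deviation of a reading: 0.5 percentage points)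

- the set-up with the highest amount of product at the outlet or at the end, in percent of the substrate put in ("none" if the first two lie within 2 percentage points) (Thursday's / Saturday's / Sunday's / Monday's / none)
- amount of product at the outlet or at the end, in percent of the substrate put in, Thursday's
- amount of product at the outlet or at the end, in percent of the substrate put in, Saturday's
- amount of product at the outlet or at the end, in percent of the substrate put in, Sunday's
- amount of product at the outlet or at the end, in percent of the substrate put in, Monday's

- the stated concentrations are those of everything mixed, before any reaction; amounts are the same in each set-up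
- what was read earlier has a scatter of 0.5 percentage points, one standard deviation
- candidate steps: reagent + free catalyst <-> catalyst intermediate A; catalyst intermediate A -> catalyst intermediate B; substrate + catalyst intermediate B -> catalyst intermediate C; catalyst intermediate C -> free catalyst + product; 2 catalyst intermediate A -> spent catalyst
- the feed brings no volume worth counting
- the earlier runs were made in a closed, stirred flask

**The border.** From gamma to beta the charge grows 2.00-fold and the first reading 1.60-fold. From beta to delta the charge grows 1.96-fold, but the first reading grows less, 1.21-fold. The habit bends.

**Both ends.** At high concentration I let product grow evenly in time; at low concentration it is pseudo-first-order in the reagent left. I join them as rate = R c/(K + c), where x is the fraction of substrate made into product, c₀ the substrate charged, e the equivalents of reagent (the limiting reagent), c = c₀(e − x) and R the ceiling. Integrating gives a budget D = Rt = x + (K/c₀) ln(e/(e − x)), an even part plus a tail. The final readings of gamma and delta give K = 0.503 M, the knee concentration: the reagent concentration at which the rate stands at half its ceiling. They also give D = 2.50 for 15.0 h. Beta, left out of that pair, spends 2.56. Its reagent starts at 0.532 M, close to K, so neither end holds there.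

**My reckoning.** Saturday's has beta's charges, so I take beta's last reading, 81.4 %. Sunday's tank balance, x = D c/(K + c), gives 64.1 %. In the earlier runs substrate and reagent fall together at 0.95 equiv, so I do not part them and count a dosed charge of either as arriving 3.75 h late on average. I then reckon Thursday's and Monday's like beta at 11.2 h, about 69.0 %. That puts Saturday's first, ahead by more than the margin.

**The forecast.** Parting from me on the dosed flasks, it says 80.5 %, 81.4 %, 65 % and 72 % for Thursday's, Saturday's, Sunday's and Monday's, best none, holding for Thursday's that “substrate is rarely limiting”.

**The flask.** It gives 75.3 %, 80.6 %, 64.1 % and 72.6 % in that order, best Saturday's.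

    reagent + free catalyst ⇌ catalyst intermediate A (K = 0.500 M⁻¹, k = 0.130 M⁻¹ s⁻¹)
    catalyst intermediate A → catalyst intermediate B (k = 0.0700 s⁻¹)
    substrate + catalyst intermediate B → catalyst intermediate C (k = 0.0590 M⁻¹ s⁻¹)
    catalyst intermediate C → free catalyst + product (k = 0.0110 s⁻¹)
    2 catalyst intermediate A → spent catalyst (k = 0.0130 M⁻¹ s⁻¹)

**The neighbour.** Thursday's and Monday's both end above my estimate. Saturday's 80.6 % spends 2.50 of the budget. The neighbour is Saturday's with 1.4 M of substrate, equivalents, loadings and time held. With x close to e the even part costs e, so the tail gets D − e, and x = e(1 − exp(−(D − e)c₀/K)) gives 93.7 %. That flask gives 94.0 %, with 0.99 % of its reagent charge left unbound.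

Readings and results come from a simulation with made-up constants.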